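The target is labelled by indene numbering: C1/C3 carry the methyls, C2 the ketone, C4 the acid, C5 the styryl group. The cyclohexene ring C3a–C4–C5–C6=C7–C7a is a Diels–Alder retron, so C5 is an sp2 diene terminus in an open chain and can be joined to the styryl CH by cross-coupling. A linear gem-dibromodiene enal, whose C1–C3 stereotriad comes from one Evans aldol and a relayed hydroboration, takes up a styryl and then an ethyl group at C5 in one flask. The tetraene so formed closes both rings by intramolecular Diels–Alder reaction, the C1 and C3 methyls dictating C3a, C4, C5 and C7a. Desilylation and oxidation finish the synthesis.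

Key step: step 8

Remark: the formyl ylide used in steps 4 and 7 and the two potassium trifluoroborates used in step 8 are taken as commercial reagents.

Step 1
Reactants: 1 (S)-4-benzyl-3-propanoyl-1,3-oxazolidin-2-one; 2 methacrolein
Product: 3 (S)-4-benzyl-3-[(2S,3S)-3-hydroxy-2,4-dimethylpent-4-enoyl]-1,3-oxazolidin-2-one
Conditions: Bu2BOTf, Et3N, CH2Cl2, −78 to 0 °C; 2, −78 to 0 °C; then pH 7 buffer, MeOH, H2O2, 0 °C
Reagents that add atoms: methacrolein CC(=C)C=O
Why: Evans syn-aldol reaction, in which the (Z)-boron enolate of 1 adds to 2 through a closed chair transition state on the enolate face away from the benzyl group, which should set the 2,3-syn pair as (2S,3S), the later C1 and C2.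

Step 2
Reactants: 3; 4 tert-butyldimethylsilyl trifluoromethanesulfonate
Product: 5 (S)-4-benzyl-3-[(2S,3S)-3-[(tert-butyldimethylsilyl)oxy]-2,4-dimethylpent-4-enoyl]-1,3-oxazolidin-2-one
Conditions: 2,6-lutidine, CH2Cl2, −78 to 0 °C
Reagents that add atoms: tert-butyldimethylsilyl trifluoromethanesulfonate CC(C)(C)[Si](C)(C)OS(=O)(=O)C(F)(F)F
Why: Silylation of the secondary alcohol with the silyl triflate and a hindered pyridine base is fast at low temperature and leaves the imide untouched.

Step 3
Reactants: 5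
Product: 6 (2R,3S)-3-[(tert-butyldimethylsilyl)oxy]-2,4-dimethylpent-4-en-1-ol
Conditions: LiBH4, MeOH (1 equiv), THF, 0 °C
Reagents that add atoms: none
Why: Reductive cleavage of the N-acyl oxazolidinone by LiBH4, which attacks the exocyclic carbonyl and releases the auxiliary, should give the primary alcohol without touching either stereocentre.

Step 4
Reactants: 6; 7 2-(triphenylphosphoranylidene)butanal
Product: 9 (2E,4R,5S)-5-[(tert-butyldimethylsilyl)oxy]-2-ethyl-4,6-dimethylhepta-2,6-dienal, via silyloxy pentenal 8 (not isolated)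
Conditions: PhI(OAc)2, TEMPO (cat.), CH2Cl2, rt; then 7, toluene, 80 °C
Reagents that add atoms: 2-(triphenylphosphoranylidene)butanal CCC(C=O)=P(c1ccccc1)(c1ccccc1)c1ccccc1
Why: Nitroxyl-catalysed oxidation of the primary alcohol is followed in the same flask by a Wittig reaction with the formyl-stabilised ylide, which should give the (E)-trisubstituted enal and stop after one homologation because the enal product is a poorer electrophile than 8.

Step 5
Reactants: 9; 10 tetrabromomethane
Product: 11 tert-butyl{[(3S,4R,5E)-8,8-dibromo-6-ethyl-2,4-dimethylocta-1,5,7-trien-3-yl]oxy}dimethylsilane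
Conditions: CBr4, PPh3, CH2Cl2, 0 °C
Reagents that add atoms: tetrabromomethane BrC(Br)(Br)Br
Why: Ramirez dibromo-olefination (first stage of the Corey–Fuchs sequence), in which the ylide Ph3P=CBr2 formed from CBr4 and PPh3 converts the enal carbonyl into the 1,1-dibromoalkene carbon that becomes C5.

Step 6
Reactants: 11; 12 hydrogen peroxide
Product: 13 (2R,3S,4R,5E)-8,8-dibromo-3-[(tert-butyldimethylsilyl)oxy]-6-ethyl-2,4-dimethylocta-5,7-dien-1-ol
Conditions: 9-BBN, THF, 0 °C to rt; then NaOH, H2O2, H2O, 0 °C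
Reagents that add atoms: hydrogen peroxide OO
Why: Hydroboration–oxidation with 9-BBN should touch only the terminal 1,1-disubstituted alkene and, by acyclic 1,2-induction in the conformer minimised for allylic 1,3-strain, add to the face opposite the branched chain, so that the new methyl stereocentre (the later C3) is anti to the silyloxy group, the minor isomer being removed by chromatography.

Step 7
Reactants: 13; 7 2-(triphenylphosphoranylidene)butanal
Product: 15 (2E,4R,5S,6R,7E)-10,10-dibromo-5-[(tert-butyldimethylsilyl)oxy]-2,8-diethyl-4,6-dimethyldeca-2,7,9-trienal, via dibromo dienal 14 (not isolated)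
Conditions: PhI(OAc)2, TEMPO (cat.), CH2Cl2, rt; then 7, toluene, 80 °C
Reagents that add atoms: 2-(triphenylphosphoranylidene)butanal CCC(C=O)=P(c1ccccc1)(c1ccccc1)c1ccccc1
Why: The oxidation–Wittig sequence of step 4 is repeated at the other terminus to install the (E)-2-ethyl enal dienophile, the gem-dibromodiene being too hindered and electron-poor to act as a diene toward it at 80 °C.

Step 8
Reactants: 15; 16 potassium trifluoro[(E)-2-phenylethenyl]borate; 17 potassium ethyltrifluoroborate
Product: 20 (1R,2S,3R,3aS,4S,5R,7aS)-2-[(tert-butyldimethylsilyl)oxy]-4,5,7-triethyl-1,3-dimethyl-5-[(E)-2-phenylethenyl]-2,3,3a,4,5,7a-hexahydro-1H-indene-4-carbaldehyde, via bromotriene enal 18 (not isolated), via tetraene enal 19 (not isolated)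
Conditions: 16, Pd(PPh3)4 (cat.), Cs2CO3, toluene/H2O 3:1, 50 °C; then 17, PdCl2(dppf) (cat.), Cs2CO3, 75 °C; then 100 °C
Reagents that add atoms: potassium trifluoro[(E)-2-phenylethenyl]borate [K+].F[B-](F)(F)/C=C/c1ccccc1; potassium ethyltrifluoroborate [K+].CC[B-](F)(F)F
Why: Zerovalent palladium from Pd(PPh3)4 inserts first into the C–Br bond trans to the chain (the cis bromide is shielded by the ethyl-bearing C7) and Suzuki–Miyaura transfer of the styryl group forms the C5–styryl bond, after which insertion into the remaining (Z)-bromide and transfer of ethyl with retention give tetraene 19, which on heating closes by a normal-demand intramolecular Diels–Alder reaction. The closest known reaction types are the one-pot sequential coupling of 1,1-dibromoalkenes with an alkenyl- and then an alkyltrifluoroborate and the tandem cross-coupling/cycloaddition of trienes with a three-atom tether. The cyclohexene ring closes by the concerted suprafacial [4+2] union of C4 with C5 and of C3a with C7a, and the cyclopentane ring closes in the same event because the tether C1–C2–C3 joins the diene terminus C7a to the dienophile terminus C3a. C4 and C5 follow from the (E)-enal and (E,E)-diene geometries with the formyl group endo, and the trans ring fusion at C3a/C7a follows from this endo mode, reinforced by the C7 ethyl group, which clashes with the tether in the cis-fused transition state. The face is fixed by allylic 1,3-strain: H1 must lie in the plane of the C7a=C7 bond next to the C7 ethyl group and H3 in the plane of the C3a=C4 bond next to the C4 ethyl group, so both methyls point outward and only the transition state leading to (3aS,4S,5R,7aS) is free of a methyl/ethyl clash. The step needs the order styryl-then-ethyl at C5 and coupling before cycloaddition; the first is secured by the steric difference between the two bromides, the second by the bromine-bearing diene terminus, which makes 15 and 18 poor dienes until ethyl has replaced bromine.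

Step 9
Reactants: 20
Product: 21 (1R,2S,3R,3aS,4S,5R,7aS)-4,5,7-triethyl-2-hydroxy-1,3-dimethyl-5-[(E)-2-phenylethenyl]-2,3,3a,4,5,7a-hexahydro-1H-indene-4-carbaldehyde
Conditions: HF·pyridine, pyridine, THF, 0 °C to rt
Reagents that add atoms: none
Why: Fluoride-mediated cleavage of the silyl ether under buffered conditions should spare the non-enolisable aldehyde, and the free hydroxyl lies on the ring face opposite the C3a–C4 bond and so cannot close a lactol.

Step 10
Reactants: 21; 22 water
Product: 23 norspiculoic acid A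
Conditions: CrO3, H2SO4, H2O, acetone, 0 °C
Reagents that add atoms: water O
Why: Jones oxidation should convert the secondary alcohol into the C2 ketone through its chromate ester and the aldehyde, through its hydrate, into the C4 acid in one operation, and C1 and C3 already hold the more stable arrangement with each methyl trans to its ring neighbour, so acid-promoted enolisation cannot erode them.

Compound list
1 | (S)-4-benzyl-3-propanoyl-1,3-oxazolidin-2-one | CCC(=O)N1[C@@H](Cc2ccccc2)COC1=O | starting material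
2 | methacrolein (2-methylprop-2-enal) | CC(=C)C=O | starting material
3 | (S)-4-benzyl-3-[(2S,3S)-3-hydroxy-2,4-dimethylpent-4-enoyl]-1,3-oxazolidin-2-one | C=C(C)[C@@H](O)[C@H](C)C(=O)N1[C@@H](Cc2ccccc2)COC1=O | intermediate
4 | tert-butyldimethylsilyl trifluoromethanesulfonate | CC(C)(C)[Si](C)(C)OS(=O)(=O)C(F)(F)F | starting material
5 | (S)-4-benzyl-3-[(2S,3S)-3-[(tert-butyldimethylsilyl)oxy]-2,4-dimethylpent-4-enoyl]-1,3-oxazolidin-2-one | C=C(C)[C@@H](O[Si](C)(C)C(C)(C)C)[C@H](C)C(=O)N1[C@@H](Cc2ccccc2)COC1=O | intermediate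
6 | (2R,3S)-3-[(tert-butyldimethylsilyl)oxy]-2,4-dimethylpent-4-en-1-ol | C=C(C)[C@@H](O[Si](C)(C)C(C)(C)C)[C@H](C)CO | intermediate
7 | 2-(triphenylphosphoranylidene)butanal | CCC(C=O)=P(c1ccccc1)(c1ccccc1)c1ccccc1 | starting material
8 | (2S,3S)-3-[(tert-butyldimethylsilyl)oxy]-2,4-dimethylpent-4-enal | C=C(C)[C@@H](O[Si](C)(C)C(C)(C)C)[C@H](C)C=O | intermediate (not isolated)
9 | (2E,4R,5S)-5-[(tert-butyldimethylsilyl)oxy]-2-ethyl-4,6-dimethylhepta-2,6-dienal | C=C(C)[C@@H](O[Si](C)(C)C(C)(C)C)[C@H](C)/C=C(CC)/C=O | intermediate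
10 | tetrabromomethane | BrC(Br)(Br)Br | starting material
11 | tert-butyl{[(3S,4R,5E)-8,8-dibromo-6-ethyl-2,4-dimethylocta-1,5,7-trien-3-yl]oxy}dimethylsilane | C=C(C)[C@@H](O[Si](C)(C)C(C)(C)C)[C@H](C)/C=C(CC)/C=C(Br)Br | intermediate
12 | hydrogen peroxide | OO | starting material
13 | (2R,3S,4R,5E)-8,8-dibromo-3-[(tert-butyldimethylsilyl)oxy]-6-ethyl-2,4-dimethylocta-5,7-dien-1-ol | OC[C@@H](C)[C@@H](O[Si](C)(C)C(C)(C)C)[C@H](C)/C=C(CC)/C=C(Br)Br | intermediate
14 | (2S,3S,4R,5E)-8,8-dibromo-3-[(tert-butyldimethylsilyl)oxy]-6-ethyl-2,4-dimethylocta-5,7-dienal | O=C[C@@H](C)[C@@H](O[Si](C)(C)C(C)(C)C)[C@H](C)/C=C(CC)/C=C(Br)Br | intermediate (not isolated)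
15 | (2E,4R,5S,6R,7E)-10,10-dibromo-5-[(tert-butyldimethylsilyl)oxy]-2,8-diethyl-4,6-dimethyldeca-2,7,9-trienal | O=C/C(CC)=C/[C@@H](C)[C@@H](O[Si](C)(C)C(C)(C)C)[C@H](C)/C=C(CC)/C=C(Br)Br | intermediate
16 | potassium trifluoro[(E)-2-phenylethenyl]borate | [K+].F[B-](F)(F)/C=C/c1ccccc1 | starting material
17 | potassium ethyltrifluoroborate | [K+].CC[B-](F)(F)F | starting material
18 | (2E,4R,5S,6R,7E,9Z,11E)-10-bromo-5-[(tert-butyldimethylsilyl)oxy]-2,8-diethyl-4,6-dimethyl-12-phenyldodeca-2,7,9,11-tetraenal | O=C/C(CC)=C/[C@@H](C)[C@@H](O[Si](C)(C)C(C)(C)C)[C@H](C)/C=C(CC)/C=C(Br)/C=C/c1ccccc1 | intermediate (not isolated)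
19 | (2E,4R,5S,6R,7E,9E,11E)-5-[(tert-butyldimethylsilyl)oxy]-2,8,10-triethyl-4,6-dimethyl-12-phenyldodeca-2,7,9,11-tetraenal | O=C/C(CC)=C/[C@@H](C)[C@@H](O[Si](C)(C)C(C)(C)C)[C@H](C)/C=C(CC)/C=C(CC)/C=C/c1ccccc1 | intermediate (not isolated)
20 | (1R,2S,3R,3aS,4S,5R,7aS)-2-[(tert-butyldimethylsilyl)oxy]-4,5,7-triethyl-1,3-dimethyl-5-[(E)-2-phenylethenyl]-2,3,3a,4,5,7a-hexahydro-1H-indene-4-carbaldehyde | CCC1=C[C@](/C=C/c2ccccc2)(CC)[C@@](CC)(C=O)[C@H]2[C@H]1[C@@H](C)[C@H](O[Si](C)(C)C(C)(C)C)[C@@H]2C | intermediate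
21 | (1R,2S,3R,3aS,4S,5R,7aS)-4,5,7-triethyl-2-hydroxy-1,3-dimethyl-5-[(E)-2-phenylethenyl]-2,3,3a,4,5,7a-hexahydro-1H-indene-4-carbaldehyde | CCC1=C[C@](/C=C/c2ccccc2)(CC)[C@@](CC)(C=O)[C@H]2[C@H]1[C@@H](C)[C@H](O)[C@@H]2C | intermediate
22 | water | O | starting material
23 | norspiculoic acid A, (1R,3R,3aS,4S,5R,7aS)-4,5,7-triethyl-1,3-dimethyl-2-oxo-5-[(E)-2-phenylethenyl]-2,3,3a,4,5,7a-hexahydro-1H-indene-4-carboxylic acid | CCC1=C[C@](/C=C/c2ccccc2)(CC)[C@@](CC)(C(=O)O)[C@H]2[C@H]1[C@@H](C)C(=O)[C@@H]2C | target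

Total step count: 10
Longest linear sequence: 10 steps (1 to 23)

Steps most likely to fail

Step 8. The bromotriene may cyclise before the ethyl group is transferred, and carbonate at 75 to 100 °C may deprotonate the enal at its γ-carbon (C3), which would lead to epimerisation or loss of silanolate. The fallback sets out from 15 and rejoins the route at 23. Pinnick oxidation (NaClO2, NaH2PO4, 2-methylbut-2-ene, t-BuOH/H2O) should give the dibromo trienoic acid F1. Under the same two coupling stages (16, then 17, Cs2CO3, aqueous toluene) this acid reacts as its cesium carboxylate, which is neither a dienophile nor acidic at the γ-carbon, so time and temperature for the ethyl transfer are no longer limited. Acidification with HCl should give the tetraene acid F2, which is heated in toluene at 110 °C to close both rings and give the bicyclic silyloxy acid F3. HF·pyridine should then give the hydroxy acid F4, and Dess–Martin periodinane should oxidise it to 23.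

Step 10. Chromic acid may attack the styryl double bond, or the hindered neopentyl aldehyde may be oxidised too slowly. The fallback sets out from 21 and rejoins the route at 23. Dess–Martin periodinane (NaHCO3, CH2Cl2, 0 °C) should give the keto aldehyde F5, and Pinnick oxidation (NaClO2, NaH2PO4, 2-methylbut-2-ene, t-BuOH/H2O) should then give 23 without any strong acid or chromium reagent.

Step 7. Prolonged heating in the Wittig stage may epimerise the α-carbon of aldehyde 14 or start a premature cycloaddition of 15. The fallback sets out from 13 and rejoins the route at 15. Dess–Martin periodinane at 0 °C should give 14, used crude. A Horner–Wadsworth–Emmons reaction with the sodium salt of triethyl 2-phosphonobutanoate (NaH, THF, 0 °C) should give the ethyl trienoate F6, whose (E) isomer is separated. Reduction with i-Bu2AlH at −78 °C should give the allylic alcohol F7, and MnO2 in CH2Cl2 at room temperature should give 15, so that no stage is run above room temperature.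

Further compounds
F1 | step 8 | (2E,4R,5S,6R,7E)-10,10-dibromo-5-[(tert-butyldimethylsilyl)oxy]-2,8-diethyl-4,6-dimethyldeca-2,7,9-trienoic acid | OC(=O)/C(CC)=C/[C@@H](C)[C@@H](O[Si](C)(C)C(C)(C)C)[C@H](C)/C=C(CC)/C=C(Br)Br
F2 | step 8 | (2E,4R,5S,6R,7E,9E,11E)-5-[(tert-butyldimethylsilyl)oxy]-2,8,10-triethyl-4,6-dimethyl-12-phenyldodeca-2,7,9,11-tetraenoic acid | OC(=O)/C(CC)=C/[C@@H](C)[C@@H](O[Si](C)(C)C(C)(C)C)[C@H](C)/C=C(CC)/C=C(CC)/C=C/c1ccccc1
F3 | step 8 | (1R,2S,3R,3aS,4S,5R,7aS)-2-[(tert-butyldimethylsilyl)oxy]-4,5,7-triethyl-1,3-dimethyl-5-[(E)-2-phenylethenyl]-2,3,3a,4,5,7a-hexahydro-1H-indene-4-carboxylic acid | CCC1=C[C@](/C=C/c2ccccc2)(CC)[C@@](CC)(C(=O)O)[C@H]2[C@H]1[C@@H](C)[C@H](O[Si](C)(C)C(C)(C)C)[C@@H]2C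
F4 | step 8 | (1R,2S,3R,3aS,4S,5R,7aS)-4,5,7-triethyl-2-hydroxy-1,3-dimethyl-5-[(E)-2-phenylethenyl]-2,3,3a,4,5,7a-hexahydro-1H-indene-4-carboxylic acid | CCC1=C[C@](/C=C/c2ccccc2)(CC)[C@@](CC)(C(=O)O)[C@H]2[C@H]1[C@@H](C)[C@H](O)[C@@H]2C
F5 | step 10 | (1R,3R,3aS,4S,5R,7aS)-4,5,7-triethyl-1,3-dimethyl-2-oxo-5-[(E)-2-phenylethenyl]-2,3,3a,4,5,7a-hexahydro-1H-indene-4-carbaldehyde | CCC1=C[C@](/C=C/c2ccccc2)(CC)[C@@](CC)(C=O)[C@H]2[C@H]1[C@@H](C)C(=O)[C@@H]2C
F6 | step 7 | ethyl (2E,4R,5S,6R,7E)-10,10-dibromo-5-[(tert-butyldimethylsilyl)oxy]-2,8-diethyl-4,6-dimethyldeca-2,7,9-trienoate | CCOC(=O)/C(CC)=C/[C@@H](C)[C@@H](O[Si](C)(C)C(C)(C)C)[C@H](C)/C=C(CC)/C=C(Br)Br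
F7 | step 7 | (2E,4R,5S,6R,7E)-10,10-dibromo-5-[(tert-butyldimethylsilyl)oxy]-2,8-diethyl-4,6-dimethyldeca-2,7,9-trien-1-ol | OC/C(CC)=C/[C@@H](C)[C@@H](O[Si](C)(C)C(C)(C)C)[C@H](C)/C=C(CC)/C=C(Br)Br
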